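| setting | epsilon | delta | beta | gamma | eta |
|---|---|---|---|---|---|
| Xa | 0.500 M | 0.250 M | 0.500 M | 0.500 M | 0.500 M |
| Xb | 0.500 M | 0.250 M | 0.500 M | 1.50 M | 0.500 M |
| Xc | 0.00500 M | 0.00500 M | 0.0100 M | 0.00500 M | 0.00500 M |
| time |  |  |  |  | 72 h |

- epsilon run (time / h: [Xa] / M): 0.96: 0.4623; 1.5: 0.4475; 2.4: 0.4186; 3.8: 0.3719; 6.0: 0.3158; 9.6: 0.2415; 15: 0.1744; 24: 0.1243
- delta run (time / h: [Xa] / M): 0.96: 0.2317; 1.5: 0.2224; 2.4: 0.2089; 3.8: 0.1862; 6.0: 0.1574; 9.6: 0.1203; 15: 0.0863; 24: 0.0538
- beta run (time / h: [Xa] / M): 0.96: 0.4340; 1.5: 0.3965; 2.4: 0.3473; 3.8: 0.2843; 6.0: 0.2034; 9.6: 0.1298; 15: 0.0886; 24: 0.0798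
- gamma run (time / h: [Xa] / M): 0.96: 0.4568; 1.5: 0.4328; 2.4: 0.3947; 3.8: 0.3423; 6.0: 0.2751; 9.6: 0.1873; 15: 0.1039; 24: 0.0404

(scatter of a reading: 0.002 M)

- apparent order in [Xc] of the starting rate, round the charge of the epsilon run (the rate where two percent of its Xa have turned into Xp)
- apparent order in [Xb] of the starting rate, round the charge of the epsilon run (the rate where two percent of its Xa have turned into Xp)
- Xa in the eta run at 72 h, as a share of the Xa charged
- which of these the readings show (the product speeds the reaction / the product binds the substrate / the product reacts on with the second partner / the second partner is lost by itself / nothing beyond the main steps / two substrates go astray together)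

- Overall: Xa + Xb -> Xp, with Xc as catalyst.
- Constant volume, constant temperature.
- A reading of a species includes what of it is bound.
- "The second partner" is Xb.
- An order is taken over about fifteen percent of the charge, up and down.

1. We begin with an easy step. Each Xa turned takes one Xb, and epsilon, beta and eta are each charged with equal amounts of the two. Any Xb lost in another way therefore leaves one Xa without a partner. When Xb comes to zero, the Xa still read, bound form counted, equals that extra loss. We call this the stranded Xa.

2. Now we turn the question round. For eta to run through, its stranded Xa must be close to zero, and beta is the run that tests this. At the pace of its stretch from 6.0 h to 9.6 h, beta should read 0.0288 M at 24 h, but it reads 0.0798 M. We take that reading as beta's stranded Xa.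

3. Next we solve both ends. We assume the extra loss goes with the product present. The readings at 24 h allow this: delta keeps 21.5% of its charge and epsilon 24.9%, a smaller share at the smaller charge. At the start there is no product, so the loss per Xa turned begins at zero and grows in step with the Xa turned. Summed up, the stranded Xa is the leak number times the square of the Xa turned, divided by 2. At the stop, the Xa turned is the charge minus the stranded Xa, which joins the two ends in one quadratic equation.

4. Beta gives 0.904 M⁻¹, the leak number: 2 times the stranded Xa, divided by the square of the Xa turned. We take the pace of turning as proportional to Xc and the extra loss as free of it. Eta holds 0.00500 M against beta's 0.0100 M, so for eta the number becomes 1.81 M⁻¹. The equation then strands 0.126 M, which is 25.3% of eta's charge.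

5. The forecast says 0.98 for Xc, 0.28 for Xb, 21% and the product reacts on with the second partner. In its words, “Beta stalls near 0.08 M and epsilon bends down, but gamma does not stall, so Xb is running out”. Its share for eta lies below ours.

6. The simulation gives 1.0, 0.31, 23.3% and the product reacts on with the second partner, and the forecast stands within its margins.

    Xc + Xa → Xc.Xa (23.04 M⁻¹ h⁻¹)
    Xc.Xa + Xb → Xp + Xc (47.88 M⁻¹ h⁻¹)
    Xp + Xb → Xq (0.2149 M⁻¹ h⁻¹)

The step from Xp + Xb to Xq makes Xb the limiting reagent and strands the Xa of eta. Read back through the same rule, the 23.3% of eta gives a leak number of 1.59 M⁻¹, smaller than the 1.81 M⁻¹ carried over from beta's 0.904 M⁻¹. The second flask is eta with that step taken away, so its leak number is zero, and at 72 h it keeps 0.543% of the Xa charged.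

Readings and results come from a simulation with made-up constants, noise included.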